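**Retrosynthetic overview**
- The target is (R)-1,1-bis(2,4,5-trimethoxyphenyl)propan-2-ol; because the two aryl groups are identical, C2 is the only stereocentre.
- C2–O/C1–H disconnection: enantioface-selective hydroboration–oxidation of the achiral, mirror-symmetric 1,1-bis(2,4,5-trimethoxyphenyl)prop-1-ene creates that stereocentre in the last step.
- The alkene comes from two aryl–C bonds plus loss of water: two equivalents of 2,4,5-trimethoxyphenyllithium add to ethyl propanoate.
- The aryllithium comes from 1,2,4-trimethoxybenzene by regioselective bromination and Br–Li exchange.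
- No ring is formed; both benzene rings are carried through intact from 1,2,4-trimethoxybenzene.

Assumption: only substrates, building blocks, intermediates and products are numbered; reagents (NBS, n-BuLi, the IpcBH2·TMEDA adduct, H2O2) are named on the Conditions and Reagents lines.

**Step 1**
Reactants: 1 1,2,4-trimethoxybenzene
Product: 2 1-bromo-2,4,5-trimethoxybenzene
Conditions: NBS (1.0 equiv), MeCN, 0 °C → rt, 1 h
Reagents that add atoms: N-bromosuccinimide, O=C1CCC(=O)N1Br
Why: Electrophilic aromatic bromination (SEAr) goes to C5, the only unhindered position that is para to one methoxy group and ortho to another.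

**Step 2**
Reactants: 2 1-bromo-2,4,5-trimethoxybenzene (2.1 equiv); 3 ethyl propanoate (1.0 equiv)
Product: 7 1,1-bis(2,4,5-trimethoxyphenyl)prop-1-ene, via aryllithium 4 (not isolated), via propiophenone 5 (not isolated), via tertiary carbinol 6 (not isolated)
Conditions: n-BuLi (2.1 equiv), THF, −78 °C, 30 min; 3, −78 → 0 °C; H2O; then TsOH·H2O (5 mol%), toluene, 60 °C
Reagents that add atoms: none
Why: Br–Li exchange outruns ortho-lithiation at −78 °C, double organolithium addition to the ester gives the tertiary carbinol through the ketone, and acid-catalysed E1 dehydration through the doubly aryl-stabilised cation gives the only possible alkene, which has no E/Z isomers.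

**Step 3**
Reactants: 7 1,1-bis(2,4,5-trimethoxyphenyl)prop-1-ene
Product: 9 (R)-1,1-bis(2,4,5-trimethoxyphenyl)propan-2-ol, via dialkylborane 8 (not isolated)
Conditions: (IpcBH2)2·TMEDA [from (−)-α-pinene] (0.6 equiv), BF3·OEt2 (1.2 equiv), THF, 25 °C, filter; 7, THF, −25 → 0 °C, 48 h; H2O, then 3 M NaOH, 30% H2O2, 0 → 25 °C
Reagents that add atoms: hydrogen peroxide, OO
Why: Brown asymmetric hydroboration–oxidation, in which IpcBH2 adds syn with boron at the non-benzylic C2, the reagent from (−)-α-pinene is predicted to give the (R)-C–B centre (by analogy: the (+)-α-pinene reagent gives S carbinols from alkenes of the type R2C=CHMe), and alkaline peroxide replaces boron by OH with retention.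

**Compound list**
1 | 1,2,4-trimethoxybenzene | COc1ccc(OC)c(OC)c1 | starting material
2 | 1-bromo-2,4,5-trimethoxybenzene | COc1cc(OC)c(Br)cc1OC | intermediate
3 | ethyl propanoate | CCC(=O)OCC | starting material
4 | (2,4,5-trimethoxyphenyl)lithium | [Li]c1cc(OC)c(OC)cc1OC | intermediate
5 | 1-(2,4,5-trimethoxyphenyl)propan-1-one | CCC(=O)c1cc(OC)c(OC)cc1OC | intermediate
6 | 1,1-bis(2,4,5-trimethoxyphenyl)propan-1-ol | CCC(O)(c1cc(OC)c(OC)cc1OC)c1cc(OC)c(OC)cc1OC | intermediate
7 | 1,1-bis(2,4,5-trimethoxyphenyl)prop-1-ene | CC=C(c1cc(OC)c(OC)cc1OC)c1cc(OC)c(OC)cc1OC | intermediate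
8 | isopinocampheyl[(2R)-1,1-bis(2,4,5-trimethoxyphenyl)propan-2-yl]borane (Ipc from (−)-α-pinene) | C[C@@H]1[C@@H](B[C@H](C)C(c3cc(OC)c(OC)cc3OC)c3cc(OC)c(OC)cc3OC)C[C@H]2C[C@@H]1C2(C)C | intermediate
9 | (R)-1,1-bis(2,4,5-trimethoxyphenyl)propan-2-ol | COc1cc(OC)c(C(c2cc(OC)c(OC)cc2OC)[C@@H](C)O)cc1OC | target

**Totals**
Total step count: 3. Longest linear sequence: 3.

**Steps most likely to fail, with fallbacks**

Step 3 (highest risk). The level of induction on this hindered, very electron-rich alkene is unproven and the sense rests on analogy, so it must be checked by chiral HPLC or Mosher ester analysis; ee may need upgrading by recrystallisation. The fallback sets out from 1 and comes back at 9. Two equivalents of 1 undergo a double Friedel–Crafts reaction with 1,1-dimethoxypropan-2-one (TfOH cat., CH2Cl2, 0 °C → rt) to give 1,1-bis(2,4,5-trimethoxyphenyl)propan-2-one F1. Corey–Bakshi–Shibata reduction of this achiral ketone ((S)-Me-CBS 20 mol%, BH3·SMe2, THF, −20 °C; large group CHAr2, small group CH3) then gives the (R)-alcohol 9.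

Step 2. The ketone 5 formed in the flask is enolisable and hindered, so the second aryllithium addition may stall by enolisation. The fallback sets out from 1 and comes back at 6. Friedel–Crafts acylation of 1 with commercial 2,4,5-trimethoxybenzoic acid in Eaton's reagent (P2O5/MsOH, 60 °C) gives the non-enolisable bis(2,4,5-trimethoxyphenyl)methanone F2. Addition of EtMgBr/CeCl3 (THF, −78 → 0 °C) gives carbinol 6, which is dehydrated to 7 as in step 2.

Step 1 (lowest risk). Over-bromination or oxidation of the very electron-rich ring would lower the yield. The fallback sets out from 1 and comes back at 7, needing no halide or organometallic. Two equivalents of 1 condense with propanal (TsOH cat., CH2Cl2, rt) to give 1,1-bis(2,4,5-trimethoxyphenyl)propane F3. DDQ (1.1 equiv, dioxane, rt) abstracts the doubly benzylic hydride and the cation loses a β-proton to give alkene 7.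

**Further compounds**
F1 | step 3 | 1,1-bis(2,4,5-trimethoxyphenyl)propan-2-one | CC(=O)C(c1cc(OC)c(OC)cc1OC)c1cc(OC)c(OC)cc1OC
F2 | step 2 | bis(2,4,5-trimethoxyphenyl)methanone | O=C(c1cc(OC)c(OC)cc1OC)c1cc(OC)c(OC)cc1OC
F3 | step 1 | 1,1-bis(2,4,5-trimethoxyphenyl)propane | CCC(c1cc(OC)c(OC)cc1OC)c1cc(OC)c(OC)cc1OC
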